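The readings stem from a simulated flask with constants of no real substance, noise included.

Delta's target at 8.00 min read 10% of the charge and beta's read 18%, a ratio of 1.80 on a reagent ratio of 1.55, so I took the making of target as roughly first order in reagent. I also assumed that each target costs one reagent.

in all of them: free catalyst 0.25 mM
- delta: substrate 0.010 M; reagent 0.011 M; run made earlier
- theta: substrate 0.010 M; reagent 0.0074 M; run made earlier
- beta: substrate 0.010 M; reagent 0.017 M; run made earlier
- teal: substrate 0.010 M (fed, over 20.0 min); reagent 0.0110 M; a stirred flask in which substrate is dosed at a steady rate over 20.0 min without added volume, worked up at 40 min; time 40 min
- ochre: substrate 0.010 M; reagent 0.0110 M (fed, over 20.0 min); all but reagent at the start; reagent goes in evenly over 20.0 min, the run ends at 40 min; time 40 min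
- green: substrate 0.010 M; reagent 0.0110 M; a single well-mixed tank run continuously and read at steady state, 40 min in it on average
- blue: substrate 0.010 M; reagent 0.0110 M; a closed flask charged with all of it at once and left for 40 min; time 40 min

| run | time / min | open intermediate / % | target / % |
|---|---|---|---|
| delta | 3.00 | 27 | 6 |
| delta | 8.00 | 33 | 10 |
| delta | 15.0 | 35 | 18 |
| delta | 25.0 | 30 | 16 |
| theta | 6.00 | 32 | 8 |
| theta | 12.0 | 36 | 9 |
| theta | 20.0 | 40 | 15 |
| theta | 25.0 | 43 | 15 |
| beta | 3.00 | 26 | 9 |
| beta | 8.00 | 27 | 18 |
| beta | 15.0 | 28 | 26 |
| beta | 25.0 | 20 | 29 |

(readings scatter by 2 percentage points)

- the stated concentrations are those of everything mixed, before any reaction; amounts are the same in each set-up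
- the numbers in the tables scatter by 2 percentage points (one standard deviation)
- the feed brings no volume worth counting
- the earlier runs were made in a closed, stirred flask
- a reading or a percentage of target counts all its forms, free or not

- the set-up with the highest amount of open intermediate at the outlet or at the end, in percent of the substrate put in ("none" if the first two lie within 2 percentage points) (teal / ochre / green / blue / none)
- amount of open intermediate at the outlet or at the end, in percent of the substrate put in, teal
- amount of open intermediate at the outlet or at the end, in percent of the substrate put in, ochre
- amount of open intermediate at the outlet or at the end, in percent of the substrate put in, green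
- amount of open intermediate at the outlet or at the end, in percent of the substrate put in, blue

Ochre differs from blue in when the reagent arrives, so I began with two extremes. With all of it in at the start, ochre is blue and trails it by nothing. With all of it in as one shot at the end of dosing, ochre trails blue by 20.0 min. I placed even feeding between them. The feed brings 0.0550 /min of the substrate charge, while delta, with its full reagent, had used about 0.0200 /min by its first reading, so the feed runs faster than that use. An evenly fed portion of reagent waits on average 10.0 min, half the dosing time, and this wait behind a flask charged at once I called the reagent lag.

So ochre at its end should stand where blue stood one lag earlier. Delta, which has blue's charge, lost open intermediate at a reading of 0.00500 /min of the charge between 15.0 min and 25.0 min, with the scatter of 2 percentage points on each reading. Taking that fall as lasting, I committed to ochre above blue by 5 points, wider than the margin. Teal and green I did not reckon.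

The forecast gave 31% for teal, 45% for ochre, 29% for green and 28% for blue, with ochre best because “opening runs with nearly free catalyst before much target forms”, which puts ochre 17 points above blue where I had 5 points.

The flask gave 28.9% in teal, 33.1% in ochre, 23.4% in green and 27.8% in blue, so ochre stood highest, 5.3 points above blue.

    target → over-reaction product (k = 0.0720 /min)
    substrate + free catalyst → free catalyst + open intermediate (k = 1800 /M/min)
    reagent + catalyst intermediate ⇌ free catalyst + target (K = 0.690, k = 100 /M/min)
    free catalyst + target ⇌ idle complex, settled at all times (K = 86.0 /M)
    free catalyst + open intermediate ⇌ catalyst intermediate (K = 2700 /M, k = 8400 /M/min)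

In blue, as charged, the forward capture of open intermediate by free catalyst has a half-life of 0.33 min and the forward reagent step on catalyst intermediate has 0.63 min, both short against the 40 min of the run, while the lag of 10.0 min is longer than that reagent step. Ochre left to 400 min, a time of which the same lag is a fraction of 0.0250, held 0% open intermediate.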